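Ring A (the bromocyclohexane) is read as a Diels–Alder retron whose CHBr–CH2 unit is the former double bond. Its bond from the ring CH2 to the C(OH)Me carbon and its bond from the ring-fusion CH to the quaternary C–Me carbon are the two σ-bonds of one [4+2] event, which closes the central ring B as well. The precursor is an enantiopure norbornane (rings C and D) with a (Z)-2-bromo-1,3-diene on a two-carbon tether at the bridgehead and an (E)-nitroalkene on the neighbouring exo position. One thermal intramolecular cycloaddition sets the quaternary carbon and the ring-fusion CH; the nitro group later becomes the methyl carbinol and the alkenyl bromide the equatorial bromide.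

Key step: step 13

Assumption: in step 8 the (S)-configured catalyst is taken to deliver the (1R,2R,4S) adduct, as the accepted transition-state model for enones predicts; the mirror-image catalyst would be used if the sense proves opposite.

Step 1
Reactants: 1 prop-2-yn-1-ol; 2 bromoethene (vinyl bromide)
Product: 3 pent-4-en-2-yn-1-ol
Conditions: PdCl2(PPh3)2 (2 mol%), CuI (4 mol%), iPr2NH, THF, 0 °C to rt
Reagents that add atoms: none
Why: Sonogashira coupling joins the terminal alkyne to vinyl bromide under mild amine-base conditions that leave the free alcohol untouched.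

Step 2
Reactants: 3 pent-4-en-2-yn-1-ol
Product: 5 (2Z)-3-bromo-2-methylpenta-2,4-dien-1-ol, via dienylmagnesium chelate 4 (not isolated)
Conditions: MeMgBr (3.5 equiv), CuI (10 mol%), Et2O/THF, −20 °C to rt; then BrCCl2CCl2Br, −78 to 0 °C
Reagents that add atoms: methylmagnesium bromide C[Mg]Br; 1,2-dibromo-1,1,2,2-tetrachloroethane BrC(Cl)(Cl)C(Cl)(Cl)Br
Why: Copper-catalysed anti-carbomagnesiation of a propargylic alcohol delivers methyl to the alkyne carbon next to the carbinol and parks magnesium on the far carbon inside a five-membered alkoxide chelate, so that bromination with retention places Br cis to CH2OH and leaves methyl cis to vinyl, which is the 2Z geometry the later cycloaddition needs.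

Step 3
Reactants: 5 (2Z)-3-bromo-2-methylpenta-2,4-dien-1-ol
Product: 6 (3Z)-3,5-dibromo-4-methylpenta-1,3-diene
Conditions: CBr4, PPh3, CH2Cl2, 0 °C
Reagents that add atoms: carbon tetrabromide BrC(Br)(Br)Br
Why: The Appel reaction converts the primary allylic alcohol into the bromide under neutral conditions by SN2 displacement without allylic transposition.

Step 4
Reactants: 6 (3Z)-3,5-dibromo-4-methylpenta-1,3-diene
Product: 8 (3Z)-4-bromo-3-methylhexa-3,5-dien-1-ol, via alkoxysilane 7 (not isolated)
Conditions: (iPrO)Me2SiCH2MgCl, Li2CuCl4 (3 mol%), THF, −40 to 0 °C; then 30% H2O2, KF, KHCO3, THF/MeOH, rt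
Reagents that add atoms: [(isopropoxydimethylsilyl)methyl]magnesium chloride CC(C)O[Si](C)(C)C[Mg]Cl; hydrogen peroxide OO
Why: Nucleophilic hydroxymethylation with the silylmethyl Grignard reagent (copper-catalysed SN2 coupling at the primary allylic carbon, the γ-carbon being fully substituted) followed by Tamao–Kumada oxidation of the C–Si bond adds one CH2OH carbon without disturbing the alkene geometry.

Step 5
Reactants: 8 (3Z)-4-bromo-3-methylhexa-3,5-dien-1-ol
Product: 9 (3Z)-3,6-dibromo-4-methylhexa-1,3-diene
Conditions: CBr4, PPh3, CH2Cl2, 0 °C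
Reagents that add atoms: carbon tetrabromide BrC(Br)(Br)Br
Why: A second Appel reaction gives the primary homoallylic bromide needed for Grignard formation.

Step 6
Reactants: 9 (3Z)-3,6-dibromo-4-methylhexa-1,3-diene; 10 3-ethoxycyclopent-2-en-1-one
Product: 13 3-[(3Z)-4-bromo-3-methylhexa-3,5-dien-1-yl]cyclopent-2-en-1-one, via Grignard reagent 11 (not isolated), via magnesium carbinolate 12 (not isolated)
Conditions: Mg, THF, rt; then 10, THF, 0 °C; then 1 M HCl, rt
Reagents that add atoms: water O
Why: Magnesium inserts into the primary C–Br bond far faster than into the hindered tetrasubstituted alkenyl bromide, and 1,2-addition to the vinylogous ester followed by acid hydrolysis (Stork–Danheiser transposition) gives the 3-substituted enone.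

Step 7
Reactants: 13 3-[(3Z)-4-bromo-3-methylhexa-3,5-dien-1-yl]cyclopent-2-en-1-one
Product: 15 4-[(3Z)-4-bromo-3-methylhexa-3,5-dien-1-yl]-2-(triisopropylsilyloxy)cyclopenta-1,3-diene, via lithium dienolate 14 (not isolated)
Conditions: LDA, THF, −78 °C; TIPSOTf, −78 to 0 °C
Reagents that add atoms: triisopropylsilyl trifluoromethanesulfonate CC(C)[Si](C(C)C)(C(C)C)OS(=O)(=O)C(F)(F)F
Why: Kinetic deprotonation at the α′-CH2 with LDA at −78 °C and O-silylation give the cross-conjugated 2-silyloxycyclopentadiene, which is used at once before 1,5-hydrogen shifts can scramble it.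

Step 8
Reactants: 15 4-[(3Z)-4-bromo-3-methylhexa-3,5-dien-1-yl]-2-(triisopropylsilyloxy)cyclopenta-1,3-diene; 16 but-3-en-2-one (methyl vinyl ketone)
Product: 17 1-[(1R,2R,4S)-1-[(3Z)-4-bromo-3-methylhexa-3,5-dien-1-yl]-5-(triisopropylsilyloxy)bicyclo[2.2.1]hept-5-en-2-yl]ethan-1-one (acetyl endo)
Conditions: (S)-1-(2-methylphenyl)-3,3-diphenyltetrahydro-1H,3H-pyrrolo[1,2-c][1,3,2]oxazaborole·Tf2NH (20 mol%), CH2Cl2, −78 °C
Reagents that add atoms: none
Why: A catalytic enantioselective Diels–Alder reaction with a chiral oxazaborolidinium Lewis acid should join the β-carbon of the enone to the unsubstituted, silyloxy-activated diene terminus and the α-carbon to the chain-bearing terminus, creating the quaternary bridgehead, with the acetyl group endo (syn to the enol ether bridge) and the catalyst-shielded enone face fixing all three stereocentres as 1R,2R,4S in one event.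

Step 9
Reactants: 17 endo-acetyl cycloadduct
Product: 18 1-[(3Z)-4-bromo-3-methylhexa-3,5-dien-1-yl]-6-endo-(prop-1-en-2-yl)-3-(triisopropylsilyloxy)bicyclo[2.2.1]hept-2-ene (configuration as in 17)
Conditions: Ph3PCH3Br, KOtBu, THF, 0 °C
Reagents that add atoms: methyltriphenylphosphonium bromide C[P+](c1ccccc1)(c1ccccc1)c1ccccc1.[Br-]
Why: Wittig methylenation converts the methyl ketone into the isopropenyl group while the silyl enol ether and the bromodiene are inert to the ylide, low temperature limiting epimerisation of the α-stereocentre.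

Step 10
Reactants: 18 isopropenyl silyl enol ether
Product: 19 4-[(3Z)-4-bromo-3-methylhexa-3,5-dien-1-yl]-3-exo-(dimethoxymethyl)-5-endo-(prop-1-en-2-yl)bicyclo[2.2.1]heptan-2-one
Conditions: HC(OMe)3, TMSOTf (10 mol%), CH2Cl2, −78 °C
Reagents that add atoms: trimethyl orthoformate COC(OC)OC
Why: Mukaiyama-type addition of the silyl enol ether to the dimethoxycarbenium ion generated from the orthoformate installs the masked formyl carbon from the exo face, the endo face of that carbon being blocked by the endo isopropenyl group across the ring.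

Step 11
Reactants: 19 exo-(dimethoxymethyl) ketone
Product: 21 1-[(3Z)-4-bromo-3-methylhexa-3,5-dien-1-yl]-3-endo-hydroxy-6-endo-(prop-1-en-2-yl)bicyclo[2.2.1]heptane-2-exo-carbaldehyde, via hydroxy acetal 20 (not isolated)
Conditions: NaBH4, MeOH, −20 °C; then 1 M HCl, THF, 0 °C to rt
Reagents that add atoms: water O
Why: Borohydride attacks the norbornanone from the exo face to give the endo alcohol trans to the exo side chain (substrate control as in other 3-substituted norbornan-2-ones), and aqueous acid then hydrolyses the dimethyl acetal to the aldehyde.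

Step 12
Reactants: 21 endo-hydroxy exo-aldehyde
Product: 24 4-[(3Z)-4-bromo-3-methylhexa-3,5-dien-1-yl]-3-exo-[(E)-2-nitroethenyl]-5-endo-(prop-1-en-2-yl)bicyclo[2.2.1]heptan-2-endo-yl acetate, via nitro aldol 22 (not isolated), via nitro diacetate 23 (not isolated)
Conditions: MeNO2, Et3N (cat.), rt; then Ac2O, DMAP (cat.), Et3N, CH2Cl2, 0 °C to rt
Reagents that add atoms: nitromethane C[N+](=O)[O-]; acetic anhydride CC(=O)OC(C)=O
Why: A Henry reaction followed by acetylation of both hydroxyls and E1cB loss of acetic acid from the β-nitro acetate gives the (E)-nitroalkene and at the same time caps the ring alcohol as an acetate.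

Step 13
Reactants: 24 (E)-nitroalkene bromodiene acetate
Product: 25 tetracyclic nitro acetate (rings A and B trans-fused; C(Br)=CH in ring A; nitro cis to the ring-fusion H)
Conditions: toluene (0.01 M), BHT (cat.), 110 °C
Reagents that add atoms: none
Why: A concerted, asynchronous thermal [4+2] cycloaddition of the electron-poor (E)-nitroalkene with the 2-bromodiene joins the diene CH2 terminus to the nitro-bearing carbon and the methyl-bearing diene terminus to the nitroalkene β-carbon; the closest known reaction type is the intramolecular Diels–Alder reaction of 1-nitrodeca-1,7,9-trienes, in which a 2-bromo substituent on the diene is a known trans-directing group. Ring A closes as the cycloadduct cyclohexene and ring B closes through the four-atom tether in a chair-like six-membered arrangement, the usual mode of a 1,7,9-decatriene. The quaternary C–Me carbon and the ring-fusion CH arise trans to one another from the anti transition state, in which the (E)-nitro group is endo, the tether leaves the diene on its outer side and the inside methyl becomes axial on ring B. Their configuration relative to the norbornane is relayed from the bridgehead and the exo carbon: the gauche exo C–C and bridgehead C–C bonds allow only one chair for ring B, so only one trans-fused adduct can form. The selectivity needed is trans over cis ring fusion, which the endo preference of the nitro group, the bromine next to the tethered diene terminus and the defined Z geometry of the diene should secure, while the nitro-bearing centre needs no control because the Nef reaction removes it. The isolated isopropenyl group and the acetate are spectators at this temperature.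

Step 14
Reactants: 25 tetracyclic nitro acetate
Product: 27 tetracyclic hydroxy ketone (β,γ-unsaturated ketone in ring A; endo OH free), via sodium nitronate 26 (not isolated)
Conditions: NaOMe, MeOH, 0 °C to rt; then TiCl3 (aq.), NH4OAc, THF, rt
Reagents that add atoms: water O
Why: A reductive Nef reaction (nitronate reduced by TiCl3 to the imine, which hydrolyses at buffered pH) converts the secondary nitro group into the ketone, and the methoxide used to form the nitronate also removes the acetate by transesterification.

Step 15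
Reactants: 27 tetracyclic hydroxy ketone
Product: 28 tetracyclic diol with alkenyl bromide and isopropenyl group (tertiary OH axial)
Conditions: MeMgBr, CeCl3, THF, −78 to 0 °C
Reagents that add atoms: methylmagnesium bromide C[Mg]Br
Why: Organocerium-mediated Grignard addition suppresses enolisation of the β,γ-unsaturated ketone, and methyl enters along the equatorial direction away from the axial angular methyl group so that the tertiary hydroxyl ends up axial and syn to that methyl, as in the target.

Step 16
Reactants: 28 tetracyclic alkenyl bromide diol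
Product: 29 CNP0295684.1 (target bromo diol)
Conditions: Co(acac)2, t-BuOOH, 1,4-cyclohexadiene, Et3SiH, n-PrOH, rt
Reagents that add atoms: none
Why: Cobalt-hydride hydrogen-atom-transfer hydrogenation (Mukaiyama-type, known for alkenyl halides) adds H• to the unhalogenated alkene carbon and the resulting α-bromo radical takes H from cyclohexadiene on the axial face anti to the angular methyl, leaving bromine equatorial, while the isopropenyl group is reduced to isopropyl in the same operation.

Compound list
1 | prop-2-yn-1-ol | C#CCO | starting material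
2 | bromoethene (vinyl bromide) | C=CBr | starting material
3 | pent-4-en-2-yn-1-ol | C=CC#CCO | intermediate
4 | bromomagnesium (2Z)-3-(bromomagnesio)-2-methylpenta-2,4-dien-1-olate (chelate) | Br[Mg]OC/C(C)=C(\[Mg]Br)C=C | intermediate
5 | (2Z)-3-bromo-2-methylpenta-2,4-dien-1-ol | OC/C(C)=C(\Br)C=C | intermediate
6 | (3Z)-3,5-dibromo-4-methylpenta-1,3-diene | BrC/C(C)=C(\Br)C=C | intermediate
7 | [(3Z)-4-bromo-3-methylhexa-3,5-dien-1-yl]dimethyl(propan-2-yloxy)silane | CC(C)O[Si](C)(C)CC/C(C)=C(\Br)C=C | intermediate
8 | (3Z)-4-bromo-3-methylhexa-3,5-dien-1-ol | OCC/C(C)=C(\Br)C=C | intermediate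
9 | (3Z)-3,6-dibromo-4-methylhexa-1,3-diene | BrCC/C(C)=C(\Br)C=C | intermediate
10 | 3-ethoxycyclopent-2-en-1-one | CCOC1=CC(=O)CC1 | starting material
11 | bromo[(3Z)-4-bromo-3-methylhexa-3,5-dien-1-yl]magnesium | Br[Mg]CC/C(C)=C(\Br)C=C | intermediate
12 | bromomagnesium 1-[(3Z)-4-bromo-3-methylhexa-3,5-dien-1-yl]-3-ethoxycyclopent-2-en-1-olate | CCOC1=CC(O[Mg]Br)(CC/C(C)=C(\Br)C=C)CC1 | intermediate
13 | 3-[(3Z)-4-bromo-3-methylhexa-3,5-dien-1-yl]cyclopent-2-en-1-one | O=C1C=C(CC/C(C)=C(\Br)C=C)CC1 | intermediate
14 | lithium 4-[(3Z)-4-bromo-3-methylhexa-3,5-dien-1-yl]cyclopenta-1,3-dien-2-olate | [Li]OC1=CCC(CC/C(C)=C(\Br)C=C)=C1 | intermediate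
15 | 4-[(3Z)-4-bromo-3-methylhexa-3,5-dien-1-yl]-2-(triisopropylsilyloxy)cyclopenta-1,3-diene | CC(C)[Si](C(C)C)(C(C)C)OC1=CCC(CC/C(C)=C(\Br)C=C)=C1 | intermediate
16 | but-3-en-2-one (methyl vinyl ketone) | CC(=O)C=C | starting material
17 | 1-[(1R,2R,4S)-1-[(3Z)-4-bromo-3-methylhexa-3,5-dien-1-yl]-5-(triisopropylsilyloxy)bicyclo[2.2.1]hept-5-en-2-yl]ethan-1-one (acetyl endo) | CC(=O)[C@@H]1C[C@H]2C[C@]1(CC/C(C)=C(\Br)C=C)C=C2O[Si](C(C)C)(C(C)C)C(C)C | intermediate
18 | 1-[(3Z)-4-bromo-3-methylhexa-3,5-dien-1-yl]-6-endo-(prop-1-en-2-yl)-3-(triisopropylsilyloxy)bicyclo[2.2.1]hept-2-ene | CC(=C)[C@@H]1C[C@H]2C[C@]1(CC/C(C)=C(\Br)C=C)C=C2O[Si](C(C)C)(C(C)C)C(C)C | intermediate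
19 | 4-[(3Z)-4-bromo-3-methylhexa-3,5-dien-1-yl]-3-exo-(dimethoxymethyl)-5-endo-(prop-1-en-2-yl)bicyclo[2.2.1]heptan-2-one | CC(=C)[C@@H]1C[C@H]2C[C@]1(CC/C(C)=C(\Br)C=C)[C@H](C(OC)OC)C2=O | intermediate
20 | 4-[(3Z)-4-bromo-3-methylhexa-3,5-dien-1-yl]-3-exo-(dimethoxymethyl)-5-endo-(prop-1-en-2-yl)bicyclo[2.2.1]heptan-2-endo-ol | CC(=C)[C@@H]1C[C@H]2C[C@]1(CC/C(C)=C(\Br)C=C)[C@H](C(OC)OC)[C@H]2O | intermediate
21 | 1-[(3Z)-4-bromo-3-methylhexa-3,5-dien-1-yl]-3-endo-hydroxy-6-endo-(prop-1-en-2-yl)bicyclo[2.2.1]heptane-2-exo-carbaldehyde | CC(=C)[C@@H]1C[C@H]2C[C@]1(CC/C(C)=C(\Br)C=C)[C@H](C=O)[C@H]2O | intermediate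
22 | 4-[(3Z)-4-bromo-3-methylhexa-3,5-dien-1-yl]-3-exo-(1-hydroxy-2-nitroethyl)-5-endo-(prop-1-en-2-yl)bicyclo[2.2.1]heptan-2-endo-ol (both carbinol epimers) | CC(=C)[C@@H]1C[C@H]2C[C@]1(CC/C(C)=C(\Br)C=C)[C@H](C(O)C[N+](=O)[O-])[C@H]2O | intermediate
23 | diacetate of 22 | CC(=C)[C@@H]1C[C@H]2C[C@]1(CC/C(C)=C(\Br)C=C)[C@H](C(OC(C)=O)C[N+](=O)[O-])[C@H]2OC(C)=O | intermediate
24 | 4-[(3Z)-4-bromo-3-methylhexa-3,5-dien-1-yl]-3-exo-[(E)-2-nitroethenyl]-5-endo-(prop-1-en-2-yl)bicyclo[2.2.1]heptan-2-endo-yl acetate | CC(=C)[C@@H]1C[C@H]2C[C@]1(CC/C(C)=C(\Br)C=C)[C@H](/C=C/[N+](=O)[O-])[C@H]2OC(C)=O | intermediate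
25 | tetracyclic nitro acetate: ring A cyclohexene with C(Br)=CH, trans-fused to ring B at the quaternary C–Me carbon and the ring-fusion CH; nitro cis to the ring-fusion H; endo acetate and endo isopropenyl on the norbornane | CC(=C)[C@@H]1C[C@H]2C[C@@]13CC[C@]1(C)C(Br)=CC[C@H]([N+](=O)[O-])[C@H]1[C@@H]3[C@H]2OC(C)=O | intermediate
26 | sodium nitronate of deacetylated 25 | CC(=C)[C@@H]1C[C@H]2C[C@@]13CC[C@]1(C)C(Br)=CCC(=[N+]([O-])[O-])[C@H]1[C@@H]3[C@H]2O.[Na+] | intermediate
27 | tetracyclic hydroxy ketone: ring A ketone at the former nitro carbon, C(Br)=CH retained, endo OH free, endo isopropenyl | CC(=C)[C@@H]1C[C@H]2C[C@@]13CC[C@]1(C)C(Br)=CCC(=O)[C@H]1[C@@H]3[C@H]2O | intermediate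
28 | tetracyclic diol: axial tertiary methyl carbinol syn to the angular methyl, C(Br)=CH in ring A, endo secondary OH, endo isopropenyl | CC(=C)[C@@H]1C[C@H]2C[C@@]13CC[C@]1(C)C(Br)=CC[C@@](C)(O)[C@H]1[C@@H]3[C@H]2O | intermediate
29 | CNP0295684.1: bromo diol with equatorial Br, axial tertiary OH, endo secondary OH, endo isopropyl | CC(C)[C@@H]1C[C@H]2C[C@@]13CC[C@]1(C)[C@@H](Br)CC[C@@](C)(O)[C@H]1[C@@H]3[C@H]2O | target

Total steps: 16. Longest linear sequence: 16 steps (from 1 to 29).

Steps most likely to fail

1. Step 13. The diene carries an inside methyl group at its reacting terminus and may cycloadd slowly, so that polymerisation of the nitroalkene or leakage into the cis-fused transition state could compete. Fallback: starting from aldehyde 21, a Horner–Wadsworth–Emmons reaction with diethyl [(phenylsulfonyl)methyl]phosphonate (LiCl, DBU, MeCN) would give the thermally robust (E)-vinyl sulfone F1. Its intramolecular Diels–Alder reaction at higher temperature (toluene, 140 °C) should give the tetracyclic sulfone F2. Deprotonation next to sulfur (LDA, THF, −78 °C) and oxidation of the carbanion with bis(trimethylsilyl) peroxide (oxidative desulfonylation) would then give ketone 27, where the route is rejoined.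

2. Step 8. The silyloxycyclopentadiene may undergo a 1,5-hydrogen shift before it is trapped, the acid catalyst may strip the silyl group, or the catalyst may shield one enone face incompletely. Fallback: starting from diene 15, an Et2AlCl-promoted Diels–Alder reaction with (S)-3-acryloyl-4-benzyl-1,3-oxazolidin-2-one (CH2Cl2, −78 °C; the auxiliary enantiomer is chosen to give the same facial sense) would give the endo imide cycloadduct F3 under auxiliary control. Transamidation (MeONHMe·HCl, AlMe3, CH2Cl2) would give the Weinreb amide F4, and MeMgBr (THF, 0 °C) would convert this into methyl ketone 17, where the route is rejoined.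

3. Step 16. Hydrogen-atom transfer to the bromine-bearing carbon followed by loss of a bromine atom would remove the halogen, and H delivery to the α-bromo radical from the equatorial side would give the axial bromide. Fallback: starting from 28, heterogeneous hydrogenation (H2, 5% Rh on Al2O3, EtOAc, rt) would add both hydrogens to the alkenyl bromide from the face opposite the axial methyl and axial hydroxyl, and would also reduce the isopropenyl group. This should give 29 directly, with no new compound on the way.

Further compounds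
F1 | step 13 | 4-[(3Z)-4-bromo-3-methylhexa-3,5-dien-1-yl]-3-exo-[(E)-2-(phenylsulfonyl)ethenyl]-5-endo-(prop-1-en-2-yl)bicyclo[2.2.1]heptan-2-endo-ol | CC(=C)[C@@H]1C[C@H]2C[C@]1(CC/C(C)=C(\Br)C=C)[C@H](/C=C/S(=O)(=O)c1ccccc1)[C@H]2O
F2 | step 13 | tetracyclic phenyl sulfone (sulfonyl in place of the nitro group of 25; endo OH free) | CC(=C)[C@@H]1C[C@H]2C[C@@]13CC[C@]1(C)C(Br)=CC[C@H](S(=O)(=O)c4ccccc4)[C@H]1[C@@H]3[C@H]2O
F3 | step 8 | (S)-4-benzyl-3-{[1-[(3Z)-4-bromo-3-methylhexa-3,5-dien-1-yl]-5-(triisopropylsilyloxy)bicyclo[2.2.1]hept-5-en-2-endo-yl]carbonyl}-1,3-oxazolidin-2-one | O=C(N1C(=O)OC[C@@H]1Cc1ccccc1)[C@@H]1C[C@H]2C[C@]1(CC/C(C)=C(\Br)C=C)C=C2O[Si](C(C)C)(C(C)C)C(C)C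
F4 | step 8 | 1-[(3Z)-4-bromo-3-methylhexa-3,5-dien-1-yl]-N-methoxy-N-methyl-5-(triisopropylsilyloxy)bicyclo[2.2.1]hept-5-ene-2-endo-carboxamide | CON(C)C(=O)[C@@H]1C[C@H]2C[C@]1(CC/C(C)=C(\Br)C=C)C=C2O[Si](C(C)C)(C(C)C)C(C)C
F0 | step 16 | none | none
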